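**Remarks on the chemistry**

- Numbering used throughout: C1 ring ketone, C2=C3 alkene, C4 acetoxy carbon, C5 ring carbinol, C6 side-chain carbinol, C7–C20 chain. The target is (4S,5S,6S), with the C4 acetate cis to the C5 hydroxyl.
- Assumption: SAMP is taken to induce the S configuration at both alpha-carbons of the dioxanone (the spatial sense known for SAMP alkylation of cyclic ketones); if the sense were opposite, the enantiomeric auxiliary would be used with no other change.
- Abbreviations: TBS = tert-butyldimethylsilyl, TMS = trimethylsilyl, TES = triethylsilyl.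

## Analysis of the target

The target is a cyclopent-2-en-1-one (ring carbons C1–C5) with the ketone at C1, the C2=C3 double bond, an acetoxy group at C4 and a tertiary hydroxyl at the fully substituted C5. C5 also carries a 1-hydroxypentadecyl chain (carbinol C6, then the unbranched C7–C20). There are three contiguous stereocentres, all S: on the ring the C4 acetate and the C5 hydroxyl are cis, so the C6 branch is trans to the acetate, and C6 lies outside the ring. The molecule is fragile: the C5 hydroxyl is a tertiary alpha-ketol (ketol rearrangement), the C6 hydroxyl is beta to the C1 carbonyl (retro-aldol loss of the chain under base), and the allylic acetate can migrate among O4, O5 and O6. The synthesis is hard for two reasons: the quaternary carbinol C5 is flanked by two oxygenated stereocentres, and the single acetyl group must go on O4 although O6 is also a secondary hydroxyl. The plan rests on the fact that C1 (ketone) and C5 (carbinol) are neighbours that both sit at a carbonyl-derived oxidation level. The C1–C5 alpha-ketol is what an acyl-anion equivalent at C1 gives when it adds to a C5 ketone. With the C2=C3 alkene set aside, that addition is the ring closure of an acyclic 1,5-keto aldehyde whose only stereocentres, C4 and C6, flank the ketone.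

## Retrosynthetic reasoning

**C4–O acetyl bond (19 from 18).** The acetate is the most labile group, so it is attached last. The forward step must pick O4 out of three hydroxyls. O5 is tertiary and unreactive; O4 differs from O6 in being the secondary partner of the ring cis-4,5-diol, which a diol-binding acylation catalyst can recognise.

**Si–O bonds (18 from 17).** The silyl groups on O4, O5 and O6 are removed together. This must be done under acidic conditions, because the free triol enone does not tolerate base.

**C2=C3 double bond (17 from 16 from 15).** The alkene is introduced after the ring exists, by dehydrogenation of the saturated ketone through its silyl enol ether. C5 is quaternary, so 15 can enolise only toward C2 and the regiochemistry is unambiguous. Keeping the alkene out of the cyclisation substrate also keeps the aldehyde of 14 a plain saturated aldehyde.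

**C1–C5 bond (15 from 14).** This is the central cut. Both carbons are carbonyl carbons in 14, so joining them needs polarity reversal at the aldehyde, which carbene catalysis supplies. The cut removes the ring and the quaternary stereocentre at once and leaves an open chain with two secondary carbinol centres. The forward reaction must make the aldehyde the donor and the ketone the acceptor, close a five-membered ring, and set C5 with the C6 branch trans to the C4 silyloxy group.

**C1 aldehyde (14 from 12).** The aldehyde is unmasked immediately before the key step by oxidative cleavage of a terminal alkene that carries one extra carbon. This avoids any borane or hydride reagent next to the C5 ketone, which a three-carbon allyl unit would have required.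

**O4 and O6 protection (12 from 11 from 10).** The isopropylidene acetal of 10 is exchanged for two acyclic silyl ethers. In 10 the ketone lies in a six-membered ring with O4 and O6; cyclisation onto that ring would give a cis-fused bicycle in which O4 and the new C5 hydroxyl are trans, the wrong C5 configuration. Acyclic ethers let the steric bias of the open chain operate.

**C6–C7 and C3–C4 bonds (10 from 9 from 6 from 3, from 1 and 2 with 4 and 7).** The C4(O)–C5(=O)–C6(O) pattern is that of protected dihydroxyacetone 1. Its two alpha-carbons are alkylated in turn as the hydrazone of auxiliary 2, first with 4 and then with 7. One auxiliary sets both centres with the same sense, which is what the (4S,6S) arrangement needs.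

## Alternatives that were turned down

**Alternative 1:** The ring is cut at C1–C2. Alkynal A1 already contains C4, C5 and C6, with O5/O6 tied as an acetonide. It would be closed by [Rh(dppe)]2(BF4)2, the aldehyde C–H bond adding across the terminal alkyne in a trans hydroacylation to give cyclopentenone A2.
- For: the enone arises directly, with no separate dehydrogenation. O4 (silyl) is distinct from O5/O6 (acetal), so the final acetylation is unambiguous. On both points this route is stronger than the chosen one.
- Against: the key step creates no stereocentre. The quaternary C5 of A1, a fully substituted alpha-alkoxy aldehyde between two carbinol centres, must be built beforehand by a separate stereocontrolled addition. Such a neopentyl-type aldehyde is a poor partner for rhodium (slow C–H insertion, decarbonylation of the acyl rhodium hydride).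
- Comparison: making A1 would take more steps than the whole approach to 14. The chosen plan lets the ring closure itself create C5 from a precursor with two easily set secondary centres.

**Alternative 2:** Here the C4–O and C5–O bonds are disconnected. Enone A3, in principle available by Pauson–Khand chemistry, would be dihydroxylated with catalytic OsO4 and an amine N-oxide from the face anti to the C6 silyloxy group, giving cis-diol A4.
- For: it is the shortest route. The cis-4,5 relationship follows from the syn addition. O6 stays silylated, so acetylation of O4 only has to beat the tertiary O5. On step count and on O4/O6 differentiation this route is stronger than the chosen one.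
- Against: the C4=C5 double bond is trisubstituted, conjugated and alpha-branched, hence electron-poor and hindered, so osmylation is slow. Both ring centres depend on one facial choice steered only by the freely rotating exocyclic centre C6, with no reagent control to fall back on. The wrong face gives an isomer that differs at C4 and C5 together.
- Comparison: the chosen plan sets C4 and C6 with an auxiliary and ties C5 to the ring centre C4 in an intramolecular step, with a chiral catalyst as a second handle. It pays with extra steps and with the O4/O6 question, which is handled in the last step.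

**Alternative 3:** The chiral pool route starts from D-mannose A5. This would be elaborated to diene A6 (vinyl on C4, acryloyl on C5) and closed at C2=C3 by the second-generation Grubbs catalyst (H2IMes)(PCy3)Cl2Ru=CHPh to the acetonide-protected cyclopentenone A7.
- For: the absolute configuration comes from the sugar, the enone forms directly, and O4/O5 (acetal) are distinct from O6 (silyl). On these points it equals or beats the chosen plan. Ring-closing metathesis to cyclopentenones is dependable.
- Against: A6 needs a long sequence from A5: removal of surplus carbinols, attachment of the C14 chain, a diastereoselective addition to build the quaternary C5, and installation of two alkenes, one a polymerisation-prone vinyl ketone. The step count would be roughly double.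
- Comparison: the chosen plan reaches 14 in seven steps from an achiral three-carbon ketone and creates C5 catalytically.

Key step: step 8

## Route

Step 1
Reactants: 1 2,2-dimethyl-1,3-dioxan-5-one; 2 SAMP, (S)-1-amino-2-(methoxymethyl)pyrrolidine
Product: 3 SAMP hydrazone of 2,2-dimethyl-1,3-dioxan-5-one
Conditions: toluene, 4 Å MS, 60 °C
Reagents that add atoms: none
Why: Hydrazone formation by condensation of the unhindered ketone with the hydrazine; removal of water drives it to completion and the acetonide is untouched.

Step 2
Reactants: 3 SAMP hydrazone of 2,2-dimethyl-1,3-dioxan-5-one; 4 1-iodotetradecane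
Product: 6 SAMP hydrazone of (4S)-2,2-dimethyl-4-tetradecyl-1,3-dioxan-5-one, via lithium azaenolate 5 (not isolated)
Conditions: t-BuLi, THF, −78 °C; then 4, −100 °C → rt
Reagents that add atoms: none
Why: Enders SAMP-hydrazone alkylation: t-BuLi gives the lithium azaenolate chelated by the methoxymethyl arm, and the primary iodide attacks the open face. For this cyclic azaenolate that should set the new centre (target C6) as S.

Step 3
Reactants: 6 SAMP hydrazone of (4S)-2,2-dimethyl-4-tetradecyl-1,3-dioxan-5-one; 7 4-iodobut-1-ene
Product: 9 SAMP hydrazone of (4S,6S)-4-(but-3-en-1-yl)-2,2-dimethyl-6-tetradecyl-1,3-dioxan-5-one, via lithium azaenolate 8 (not isolated)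
Conditions: t-BuLi, THF, −78 °C; then 7, −100 °C → rt
Reagents that add atoms: none
Why: Second Enders alkylation: kinetic deprotonation occurs at the unsubstituted alpha' methylene and the auxiliary again directs the electrophile to the same face. The new centre (target C4) should therefore also be S and the two substituents trans.

Step 4
Reactants: 9 SAMP hydrazone of (4S,6S)-4-(but-3-en-1-yl)-2,2-dimethyl-6-tetradecyl-1,3-dioxan-5-one
Product: 10 (4S,6S)-4-(but-3-en-1-yl)-2,2-dimethyl-6-tetradecyl-1,3-dioxan-5-one
Conditions: sat. aq. oxalic acid, Et2O, rt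
Reagents that add atoms: water, O
Why: Mild biphasic hydrazone hydrolysis; the auxiliary leaves as its water-soluble oxalate without epimerising the alpha centres or opening the acetonide. Unlike ozonolytic cleavage, it spares the terminal alkene.

Step 5
Reactants: 10 (4S,6S)-4-(but-3-en-1-yl)-2,2-dimethyl-6-tetradecyl-1,3-dioxan-5-one
Product: 11 (5S,7S)-5,7-dihydroxyhenicos-1-en-6-one
Conditions: TFA, THF/H2O, 0 °C → rt
Reagents that add atoms: none
Why: Acid-catalysed acetal hydrolysis; at low temperature and with short exposure the enediol pathway that would scramble the two alpha-hydroxy ketone centres should stay slow.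

Step 6
Reactants: 11 (5S,7S)-5,7-dihydroxyhenicos-1-en-6-one
Product: 12 (5S,7S)-5,7-bis[(tert-butyldimethylsilyl)oxy]henicos-1-en-6-one
Conditions: TBSOTf, 2,6-lutidine, CH2Cl2, −78 → 0 °C
Reagents that add atoms: tert-butyldimethylsilyl trifluoromethanesulfonate (TBSOTf), CC(C)(C)[Si](C)(C)OS(=O)(=O)C(F)(F)F
Why: Silylation with a silyl triflate and a hindered pyridine base protects both secondary hydroxyls without enolising the ketone. The two acyclic ethers replace the ring that would force the wrong ring fusion in step 8.

Step 7
Reactants: 12 (5S,7S)-5,7-bis[(tert-butyldimethylsilyl)oxy]henicos-1-en-6-one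
Product: 14 (4S,6S)-4,6-bis[(tert-butyldimethylsilyl)oxy]-5-oxoicosanal, via secondary ozonide 13 (not isolated)
Conditions: O3, CH2Cl2, −78 °C; then PPh3, −78 °C → rt
Reagents that add atoms: ozone, [O-][O+]=O
Why: Ozonolysis with reductive work-up; the isolated terminal alkene is the only ozone-reactive group. Cleavage leaves C1 as the aldehyde and removes the extra carbon.

Step 8
Reactants: 14 (4S,6S)-4,6-bis[(tert-butyldimethylsilyl)oxy]-5-oxoicosanal
Product: 15 (2S,3S)-3-[(tert-butyldimethylsilyl)oxy]-2-[(1S)-1-[(tert-butyldimethylsilyl)oxy]pentadecyl]-2-hydroxycyclopentan-1-one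
Conditions: cis-2-(pentafluorophenyl)-5a,10b-dihydro-4H,6H-indeno[2,1-b][1,2,4]triazolo[4,3-d][1,4]oxazin-2-ium tetrafluoroborate (15 mol %, the enantiomer matched to the keto aldehyde), Et3N (15 mol %), toluene (0.02 M), rt
Reagents that add atoms: none
Why: Intramolecular crossed aldehyde–ketone benzoin reaction under N-heterocyclic carbene catalysis, a known way to five-membered tertiary alpha-hydroxy ketones. The triazolylidene freed by Et3N adds to the unhindered aldehyde C1, proton transfer gives the nucleophilic enaminol (Breslow intermediate), and this attacks the ketone C5; collapse of the adduct releases the carbene, leaving C1 as the ketone and C5 as the carbinol. The ring closes in the 5-exo-trig mode, C1 adding to the C5 carbonyl whose oxygen stays outside the ring. Chemoselectivity is built in: only the aldehyde can become the acyl-anion equivalent, the ketone is activated as acceptor by its two alpha-silyloxy groups, and dilution suppresses aldehyde homo-coupling. The one new stereocentre, C5, is controlled by the substrate: in the forming ring the large C6 branch avoids the position cis to the C4 silyloxy group, so the new hydroxyl should come out cis to O4 (5S). The aminoindanol-derived chiral carbene is meant to reinforce this facial choice, and both antipodes are available, the matched one being chosen by trial. The weak amine base should leave C4 and C6 (both alpha to the ketone in 14) unepimerised, and after closure neither is alpha to a carbonyl any longer.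

Step 9
Reactants: 15 (2S,3S)-3-[(tert-butyldimethylsilyl)oxy]-2-[(1S)-1-[(tert-butyldimethylsilyl)oxy]pentadecyl]-2-hydroxycyclopentan-1-one
Product: 16 (4S,5S)-4-[(tert-butyldimethylsilyl)oxy]-5-[(1S)-1-[(tert-butyldimethylsilyl)oxy]pentadecyl]-1,5-bis[(trimethylsilyl)oxy]cyclopent-1-ene
Conditions: TMSOTf, Et3N, CH2Cl2, −78 → 0 °C
Reagents that add atoms: trimethylsilyl trifluoromethanesulfonate (TMSOTf), C[Si](C)(C)OS(=O)(=O)C(F)(F)F
Why: Soft enolisation gives the only possible silyl enol ether, toward C2, since C5 is quaternary; the tertiary hydroxyl is silylated at the same time. Avoiding a strong base avoids alkoxide-driven 1,2-silyl migration and ketol rearrangement.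

Step 10
Reactants: 16 (4S,5S)-4-[(tert-butyldimethylsilyl)oxy]-5-[(1S)-1-[(tert-butyldimethylsilyl)oxy]pentadecyl]-1,5-bis[(trimethylsilyl)oxy]cyclopent-1-ene
Product: 17 (4S,5S)-4-[(tert-butyldimethylsilyl)oxy]-5-[(1S)-1-[(tert-butyldimethylsilyl)oxy]pentadecyl]-5-[(trimethylsilyl)oxy]cyclopent-2-en-1-one
Conditions: Pd(OAc)2 (1.1 equiv), MeCN, rt
Reagents that add atoms: none
Why: Saegusa–Ito oxidation: palladation of the silyl enol ether at C2 and beta-hydride elimination from C3 install the C2=C3 double bond, the divalent palladium leaving as zerovalent palladium. No stereocentre is touched.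

Step 11
Reactants: 17 (4S,5S)-4-[(tert-butyldimethylsilyl)oxy]-5-[(1S)-1-[(tert-butyldimethylsilyl)oxy]pentadecyl]-5-[(trimethylsilyl)oxy]cyclopent-2-en-1-one
Product: 18 (4S,5S)-4,5-dihydroxy-5-[(1S)-1-hydroxypentadecyl]cyclopent-2-en-1-one
Conditions: 48% aq. HF, MeCN, 0 °C → rt
Reagents that add atoms: none
Why: Acidic fluoride-mediated desilylation cleaves all three silyl ethers. Acidic rather than basic fluoride is chosen because the product, a beta-hydroxy ketone and tertiary alpha-ketol, is prone to retro-aldol cleavage and rearrangement under base.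

Step 12
Reactants: 18 (4S,5S)-4,5-dihydroxy-5-[(1S)-1-hydroxypentadecyl]cyclopent-2-en-1-one
Product: 19 (1S,5S)-5-hydroxy-5-[(1S)-1-hydroxypentadecyl]-4-oxocyclopent-2-en-1-yl acetate
Conditions: AcCl (1.1 equiv), 2-aminoethyl diphenylborinate Ph2BOCH2CH2NH2 (10 mol %), i-Pr2NEt, MeCN, 0 °C → rt
Reagents that add atoms: acetyl chloride, CC(Cl)=O
Why: Borinic acid-catalysed regioselective acylation of a cis-1,2-diol: the catalyst forms a tetracoordinate borinate with the ring cis-4,5-diol and acyl transfer goes to its secondary oxygen O4, the tertiary O5 being too hindered. O6 is not part of a ring cis-diol and sits between the quaternary carbon and the chain, so it should react more slowly.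

## Compound list

1 | 2,2-dimethyl-1,3-dioxan-5-one | CC1(C)OCC(=O)CO1 | starting material
2 | SAMP, (S)-1-amino-2-(methoxymethyl)pyrrolidine | COC[C@@H]1CCCN1N | starting material
3 | SAMP hydrazone of 2,2-dimethyl-1,3-dioxan-5-one | COC[C@@H]1CCCN1N=C1COC(C)(C)OC1 | intermediate
4 | 1-iodotetradecane | CCCCCCCCCCCCCCI | starting material
5 | lithium azaenolate of 3 | COC[C@@H]1CCCN1[N-]C1=COC(C)(C)OC1.[Li+] | intermediate
6 | SAMP hydrazone of (4S)-2,2-dimethyl-4-tetradecyl-1,3-dioxan-5-one | COC[C@@H]1CCCN1N=C1COC(C)(C)O[C@H]1CCCCCCCCCCCCCC | intermediate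
7 | 4-iodobut-1-ene | C=CCCI | starting material
8 | lithium azaenolate of 6 (deprotonated at the unsubstituted alpha' carbon) | COC[C@@H]1CCCN1[N-]C1=COC(C)(C)O[C@H]1CCCCCCCCCCCCCC.[Li+] | intermediate
9 | SAMP hydrazone of (4S,6S)-4-(but-3-en-1-yl)-2,2-dimethyl-6-tetradecyl-1,3-dioxan-5-one | COC[C@@H]1CCCN1N=C1[C@H](CCC=C)OC(C)(C)O[C@H]1CCCCCCCCCCCCCC | intermediate
10 | (4S,6S)-4-(but-3-en-1-yl)-2,2-dimethyl-6-tetradecyl-1,3-dioxan-5-one | CCCCCCCCCCCCCC[C@@H]1OC(C)(C)O[C@@H](CCC=C)C1=O | intermediate
11 | (5S,7S)-5,7-dihydroxyhenicos-1-en-6-one | CCCCCCCCCCCCCC[C@H](O)C(=O)[C@@H](O)CCC=C | intermediate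
12 | (5S,7S)-5,7-bis[(tert-butyldimethylsilyl)oxy]henicos-1-en-6-one | CCCCCCCCCCCCCC[C@H](O[Si](C)(C)C(C)(C)C)C(=O)[C@@H](O[Si](C)(C)C(C)(C)C)CCC=C | intermediate
13 | secondary ozonide of 12, 3-[(3S,5S)-3,5-bis(TBS-oxy)-4-oxononadecyl]-1,2,4-trioxolane | CCCCCCCCCCCCCC[C@H](O[Si](C)(C)C(C)(C)C)C(=O)[C@@H](O[Si](C)(C)C(C)(C)C)CCC1OCOO1 | intermediate
14 | (4S,6S)-4,6-bis[(tert-butyldimethylsilyl)oxy]-5-oxoicosanal | CCCCCCCCCCCCCC[C@H](O[Si](C)(C)C(C)(C)C)C(=O)[C@@H](O[Si](C)(C)C(C)(C)C)CCC=O | intermediate
15 | (2S,3S)-3-[(tert-butyldimethylsilyl)oxy]-2-[(1S)-1-[(tert-butyldimethylsilyl)oxy]pentadecyl]-2-hydroxycyclopentan-1-one | CCCCCCCCCCCCCC[C@H](O[Si](C)(C)C(C)(C)C)[C@@]1(O)C(=O)CC[C@@H]1O[Si](C)(C)C(C)(C)C | intermediate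
16 | (4S,5S)-4-[(tert-butyldimethylsilyl)oxy]-5-[(1S)-1-[(tert-butyldimethylsilyl)oxy]pentadecyl]-1,5-bis[(trimethylsilyl)oxy]cyclopent-1-ene | CCCCCCCCCCCCCC[C@H](O[Si](C)(C)C(C)(C)C)[C@@]1(O[Si](C)(C)C)C(O[Si](C)(C)C)=CC[C@@H]1O[Si](C)(C)C(C)(C)C | intermediate
17 | (4S,5S)-4-[(tert-butyldimethylsilyl)oxy]-5-[(1S)-1-[(tert-butyldimethylsilyl)oxy]pentadecyl]-5-[(trimethylsilyl)oxy]cyclopent-2-en-1-one | CCCCCCCCCCCCCC[C@H](O[Si](C)(C)C(C)(C)C)[C@@]1(O[Si](C)(C)C)C(=O)C=C[C@@H]1O[Si](C)(C)C(C)(C)C | intermediate
18 | (4S,5S)-4,5-dihydroxy-5-[(1S)-1-hydroxypentadecyl]cyclopent-2-en-1-one | CCCCCCCCCCCCCC[C@H](O)[C@@]1(O)C(=O)C=C[C@@H]1O | intermediate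
19 | (1S,5S)-5-hydroxy-5-[(1S)-1-hydroxypentadecyl]-4-oxocyclopent-2-en-1-yl acetate | CCCCCCCCCCCCCC[C@H](O)[C@@]1(O)C(=O)C=C[C@@H]1OC(C)=O | target

## Step count and least certain steps

Total: 12 steps. Longest linear sequence: 12 steps (from 1 to 19).

**Step 8 (key step).**
- What may go wrong: the enaminol may add too slowly to the hindered, doubly alpha-branched ketone, so that intermolecular aldehyde self-condensation takes over. Facial discrimination at C5 may be insufficient. Long exposure to base before closure could epimerise C4 or C6.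

**Step 12.**
- What may go wrong: loss of site selectivity through boron binding to the acyclic 5,6-diol or the 1,3-related 4,6-diol, leading to acylation of O6 or double acylation; acetyl migration from O4 during work-up.
- Fallback (from 11, ending at 19): O4 and O6 are given different silyl groups before the ring is made.
  - Iodoetherification of 11 (I2, NaHCO3, MeCN, 0 °C) can only engage O4 (5-exo) and gives the 2-(iodomethyl)tetrahydrofuran F1.
  - Silylation of the remaining O6 hydroxyl (TBSOTf, 2,6-lutidine) gives the silyl ether F2.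
  - Zn dust with NH4Cl in EtOH opens the beta-iodo ether reductively and returns the alkene with O4 free, the hydroxy ketone F3.
  - TESOTf and 2,6-lutidine give the mixed TES/TBS ether F4.
  - Ozonolysis as in step 7 passes through the ozonide F5 to the aldehyde F6.
  - The carbene closure of step 8 gives the ketol F7; TMSOTf and Et3N give the enol ether F8; Pd(OAc)2 gives the enone F9.
  - PPTS in MeOH at 0 °C removes only the TES and TMS groups, giving the 4,5-diol F10.
  - Ac2O in pyridine then acetylates the secondary O4 beside the tertiary O5, giving the acetate F11.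
  - Aqueous HF in MeCN removes the last TBS group and delivers 19.

**Step 3.**
- What may go wrong: E2 elimination of hydrogen iodide from the homoallylic iodide by the basic, hindered azaenolate; incomplete alkylation; erosion of trans selectivity if the reaction has to be run warmer.
- Fallback (from 6 through azaenolate 8, back at 14): an activated electrophile and a later hydroboration replace the homoallyl iodide and the ozonolysis.
  - Allyl bromide alkylates 8 to the allyl hydrazone F12.
  - Oxalic acid gives the ketone F13; aqueous TFA gives the diol F14; TBSOTf gives the bis-silyl ether F15.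
  - Hydroboration with catecholborane catalysed by RhCl(PPh3)3, under which the alkene reacts faster than the ketone, gives the boronate F16.
  - Buffered H2O2 at pH 7 gives the primary alcohol F17.
  - Dess–Martin periodinane oxidises F17 to 14.

**Step 10.**
- What may go wrong: protodesilylation of the enol ether back to the ketone by the acetic acid released; slow beta-hydride elimination at the hindered ring.
- Fallback (from 16, back at 17): selenoxide elimination in place of palladium chemistry. PhSeCl in CH2Cl2 at −78 °C converts 16 into the alpha-phenylselanyl ketone F18. H2O2 with pyridine at 0 °C oxidises it to the selenoxide F19, which undergoes syn elimination toward C3, the only carbon with a beta-hydrogen, to give 17.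

## Further compounds

F1 | step 12 | (2S)-2-hydroxy-1-[(2S)-5-(iodomethyl)tetrahydrofuran-2-yl]hexadecan-1-one (mixture at the iodomethyl-bearing carbon) | CCCCCCCCCCCCCC[C@H](O)C(=O)[C@@H]1CCC(CI)O1
F2 | step 12 | O6-TBS ether of F1 | CCCCCCCCCCCCCC[C@H](O[Si](C)(C)C(C)(C)C)C(=O)[C@@H]1CCC(CI)O1
F3 | step 12 | (5S,7S)-7-[(tert-butyldimethylsilyl)oxy]-5-hydroxyhenicos-1-en-6-one | CCCCCCCCCCCCCC[C@H](O[Si](C)(C)C(C)(C)C)C(=O)[C@@H](O)CCC=C
F4 | step 12 | (5S,7S)-7-[(tert-butyldimethylsilyl)oxy]-5-[(triethylsilyl)oxy]henicos-1-en-6-one | CCCCCCCCCCCCCC[C@H](O[Si](C)(C)C(C)(C)C)C(=O)[C@@H](O[Si](CC)(CC)CC)CCC=C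
F5 | step 12 | secondary ozonide of F4 | CCCCCCCCCCCCCC[C@H](O[Si](C)(C)C(C)(C)C)C(=O)[C@@H](O[Si](CC)(CC)CC)CCC1OCOO1
F6 | step 12 | (4S,6S)-6-[(tert-butyldimethylsilyl)oxy]-5-oxo-4-[(triethylsilyl)oxy]icosanal | CCCCCCCCCCCCCC[C@H](O[Si](C)(C)C(C)(C)C)C(=O)[C@@H](O[Si](CC)(CC)CC)CCC=O
F7 | step 12 | 4-O-TES analogue of 15 | CCCCCCCCCCCCCC[C@H](O[Si](C)(C)C(C)(C)C)[C@@]1(O)C(=O)CC[C@@H]1O[Si](CC)(CC)CC
F8 | step 12 | 4-O-TES analogue of 16 | CCCCCCCCCCCCCC[C@H](O[Si](C)(C)C(C)(C)C)[C@@]1(O[Si](C)(C)C)C(O[Si](C)(C)C)=CC[C@@H]1O[Si](CC)(CC)CC
F9 | step 12 | 4-O-TES analogue of 17 | CCCCCCCCCCCCCC[C@H](O[Si](C)(C)C(C)(C)C)[C@@]1(O[Si](C)(C)C)C(=O)C=C[C@@H]1O[Si](CC)(CC)CC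
F10 | step 12 | 6-O-TBS ether of 18 | CCCCCCCCCCCCCC[C@H](O[Si](C)(C)C(C)(C)C)[C@@]1(O)C(=O)C=C[C@@H]1O
F11 | step 12 | 6-O-TBS ether of 19 | CCCCCCCCCCCCCC[C@H](O[Si](C)(C)C(C)(C)C)[C@@]1(O)C(=O)C=C[C@@H]1OC(C)=O
F12 | step 3 | SAMP hydrazone of (4S,6S)-4-allyl-2,2-dimethyl-6-tetradecyl-1,3-dioxan-5-one | COC[C@@H]1CCCN1N=C1[C@H](CC=C)OC(C)(C)O[C@H]1CCCCCCCCCCCCCC
F13 | step 3 | (4S,6S)-4-allyl-2,2-dimethyl-6-tetradecyl-1,3-dioxan-5-one | CCCCCCCCCCCCCC[C@@H]1OC(C)(C)O[C@@H](CC=C)C1=O
F14 | step 3 | (4S,6S)-4,6-dihydroxyicos-1-en-5-one | CCCCCCCCCCCCCC[C@H](O)C(=O)[C@@H](O)CC=C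
F15 | step 3 | (4S,6S)-4,6-bis[(tert-butyldimethylsilyl)oxy]icos-1-en-5-one | CCCCCCCCCCCCCC[C@H](O[Si](C)(C)C(C)(C)C)C(=O)[C@@H](O[Si](C)(C)C(C)(C)C)CC=C
F16 | step 3 | catechol boronate from F15, boron on the terminal carbon | CCCCCCCCCCCCCC[C@H](O[Si](C)(C)C(C)(C)C)C(=O)[C@@H](O[Si](C)(C)C(C)(C)C)CCCB1Oc2ccccc2O1
F17 | step 3 | (4S,6S)-4,6-bis[(tert-butyldimethylsilyl)oxy]-1-hydroxyicosan-5-one | CCCCCCCCCCCCCC[C@H](O[Si](C)(C)C(C)(C)C)C(=O)[C@@H](O[Si](C)(C)C(C)(C)C)CCCO
F18 | step 10 | C2-phenylselanyl derivative of the saturated ketone corresponding to 17 | CCCCCCCCCCCCCC[C@H](O[Si](C)(C)C(C)(C)C)[C@@]1(O[Si](C)(C)C)C(=O)C([Se]c2ccccc2)C[C@@H]1O[Si](C)(C)C(C)(C)C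
F19 | step 10 | selenoxide of F18 | CCCCCCCCCCCCCC[C@H](O[Si](C)(C)C(C)(C)C)[C@@]1(O[Si](C)(C)C)C(=O)C([Se](=O)c2ccccc2)C[C@@H]1O[Si](C)(C)C(C)(C)C
A1 | alternative 1 | 4-[1-(TBS-oxy)prop-2-yn-1-yl]-2,2-dimethyl-5-tetradecyl-1,3-dioxolane-4-carbaldehyde, stereocentres as C4, C5 and C6 of the target | CCCCCCCCCCCCCC[C@@H]1OC(C)(C)O[C@]1(C=O)[C@H](C#C)O[Si](C)(C)C(C)(C)C
A2 | alternative 1 | 5,6-O-isopropylidene 4-O-TBS derivative of 18 (spiro acetonide cyclopentenone) | CCCCCCCCCCCCCC[C@@H]1OC(C)(C)O[C@@]12C(=O)C=C[C@@H]2O[Si](C)(C)C(C)(C)C
A3 | alternative 2 | 2-[(1S)-1-[(tert-butyldimethylsilyl)oxy]pentadecyl]cyclopent-2-en-1-one | CCCCCCCCCCCCCC[C@H](O[Si](C)(C)C(C)(C)C)C1=CCCC1=O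
A4 | alternative 2 | 6-O-TBS ether of the 2,3-dihydro derivative of 18 | CCCCCCCCCCCCCC[C@H](O[Si](C)(C)C(C)(C)C)[C@@]1(O)C(=O)CC[C@@H]1O
A5 | alternative 3 | D-mannose (open-chain form) | O=C[C@@H](O)[C@@H](O)[C@H](O)[C@H](O)CO
A6 | alternative 3 | 4,5-O-isopropylidene 6-O-TBS diene with vinyl on C4 and acryloyl on C5 | CCCCCCCCCCCCCC[C@H](O[Si](C)(C)C(C)(C)C)[C@]1(C(=O)C=C)OC(C)(C)O[C@H]1C=C
A7 | alternative 3 | 4,5-O-isopropylidene 6-O-TBS derivative of 18 | CCCCCCCCCCCCCC[C@H](O[Si](C)(C)C(C)(C)C)[C@]12OC(C)(C)O[C@H]1C=CC2=O
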